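**Retrosynthetic overview**
1. Target 27 ⇐ penta-MOM flavanonol 26 (acidic removal of five MOM ethers) ⇐ phenol 24 by closing the O1–C2 bond of ring C with inversion at C2 (Mitsunobu) ⇐ silyl ether 23.
2. 23 ⇐ open-chain 1,3-diketone 22 by enantioselective hydride delivery to the ring B carbonyl carbon C2. The feature used: C3 sits between the C4 carbonyl and C2, so while ring C is open and C2 is still a ketone, C3–H is flanked by two carbonyls and epimerises freely; one reduction at C2 then fixes C2 and C3 together (dynamic kinetic resolution).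
3. 22 ⇐ C3–C4 bond by aldol addition of the ring B α-(MOM-oxy) ketone 11 to the ring A aldehyde 19, then oxidation of the C4 carbinol.
4. 19 ⇐ 2,4,6-trihydroxybenzaldehyde (prenyl ether, then para-Claisen–Cope shift that puts prenyl on C6); 11 ⇐ resorcinol (two directed lithiations: geranyl bromide at C3', then the MOM-glycolyl Weinreb amide 3 at C1').
5. Ring order: rings A and B are bought as arenes; ring C is the only ring formed (step 14).

Key step: step 12

Assumption: flavanonol numbering is used (O1, C2, C3, C4 in ring C; ring A = C4a–C8a; ring B = C1'–C6'), the target is read as the (2R,3R)-trans isomer, and the hand of the TsDPEN ligand is assigned from the usual aryl ketone model of this catalyst class.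
Abbreviations: MOM = methoxymethyl; TBS = tert-butyldimethylsilyl; prenyl = 3-methylbut-2-en-1-yl; geranyl = (2E)-3,7-dimethylocta-2,6-dien-1-yl; TsDPEN = N-tosyl-1,2-diphenylethane-1,2-diamine.

**Route**

Step 1
Reactants: 1 methyl glycolate
Product: 2 methyl 2-(methoxymethoxy)acetate
Conditions: MOMCl, i-Pr2NEt, CH2Cl2, 0 °C → rt
Reagents that add atoms: chloromethyl methyl ether (MOMCl), COCCl
Why: Williamson-type O-alkylation of the primary alcohol by the reactive α-chloro ether under amine base (MOM protection) should leave the methyl ester untouched.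

Step 2
Reactants: 2 methyl 2-(methoxymethoxy)acetate
Product: 3 N-methoxy-N-methyl-2-(methoxymethoxy)acetamide
Conditions: MeNH(OMe)·HCl, i-PrMgCl, THF, −20 °C
Reagents that add atoms: N,O-dimethylhydroxylamine hydrochloride, CNOC.Cl
Why: Weinreb amide formation by aminolysis of the ester with the chloromagnesium amide generated in the flask, whose magnesium chelate should stop cleanly at the amide.

Step 3
Reactants: 4 resorcinol
Product: 5 1,3-bis(methoxymethoxy)benzene
Conditions: NaH, MOMCl, DMF, 0 °C → rt
Reagents that add atoms: chloromethyl methyl ether (MOMCl), COCCl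
Why: Double Williamson O-alkylation of the sodium phenoxides (MOM protection) installs the two ortho-directing groups needed for both lithiations.

Step 4
Reactants: 5 1,3-bis(methoxymethoxy)benzene; 6 geranyl bromide
Product: 8 2-geranyl-1,3-bis(methoxymethoxy)benzene, via 2-lithio-1,3-bis(methoxymethoxy)benzene 7 (not isolated)
Conditions: n-BuLi, THF, 0 °C → rt; then CuI (10 mol %), 6, −78 °C → rt
Reagents that add atoms: none
Why: Directed ortho-metalation at the carbon flanked by both OMOM groups followed by copper-catalysed allylic substitution at the primary carbon of geranyl bromide should give the C-geranyl arene with the E alkene unchanged.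

Step 5
Reactants: 8 2-geranyl-1,3-bis(methoxymethoxy)benzene; 3 N-methoxy-N-methyl-2-(methoxymethoxy)acetamide
Product: 11 1-[3-geranyl-2,4-bis(methoxymethoxy)phenyl]-2-(methoxymethoxy)ethan-1-one (ring B ketone), via ring B aryllithium 9 (not isolated), via lithium hemiaminal adduct 10 (not isolated)
Conditions: n-BuLi, TMEDA, Et2O, 0 °C → rt; then 3, THF, −78 → 0 °C; AcOH
Reagents that add atoms: none
Why: A second directed ortho-metalation next to an OMOM group (coordination-controlled ring lithiation should outrun deprotonation of the benzylic–allylic CH2) followed by Weinreb ketone synthesis, in which the chelated tetrahedral adduct prevents over-addition.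

Step 6
Reactants: 12 2,4,6-trihydroxybenzaldehyde
Product: 13 2-hydroxy-4,6-bis(methoxymethoxy)benzaldehyde
Conditions: MOMCl (2.2 equiv), i-Pr2NEt, CH2Cl2, 0 °C → rt
Reagents that add atoms: chloromethyl methyl ether (MOMCl), COCCl
Why: Selective MOM protection in which the para hydroxyl and one ortho hydroxyl are alkylated while the remaining ortho hydroxyl is held back by its hydrogen bond to the aldehyde.

Step 7
Reactants: 13 2-hydroxy-4,6-bis(methoxymethoxy)benzaldehyde; 14 prenyl bromide
Product: 15 2,4-bis(methoxymethoxy)-6-(prenyloxy)benzaldehyde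
Conditions: K2CO3, DMF, rt
Reagents that add atoms: none
Why: Williamson O-alkylation of the chelated phenol by the allylic bromide in a polar aprotic solvent, where O-alkylation should dominate over C-alkylation.

Step 8
Reactants: 15 2,4-bis(methoxymethoxy)-6-(prenyloxy)benzaldehyde
Product: 18 6-hydroxy-2,4-bis(methoxymethoxy)-3-prenylbenzaldehyde, via ortho dienone 16 (not isolated), via para dienone 17 (not isolated)
Conditions: PhNEt2, 200 °C, sealed tube, argon
Reagents that add atoms: none
Why: Aromatic Claisen rearrangement to the only free ortho carbon followed by a Cope shift of the crowded 1,1-dimethylallyl dienone and tautomerisation (para-Claisen–Cope rearrangement) should deliver the unrearranged prenyl group para to the freed hydroxyl, that is on the carbon between the two OMOM groups, which is C6 of the target.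

Step 9
Reactants: 18 6-hydroxy-2,4-bis(methoxymethoxy)-3-prenylbenzaldehyde
Product: 19 6-[(tert-butyldimethylsilyl)oxy]-2,4-bis(methoxymethoxy)-3-prenylbenzaldehyde (ring A aldehyde)
Conditions: TBSCl, imidazole, DMF, rt
Reagents that add atoms: tert-butyldimethylsilyl chloride (TBSCl), CC(C)(C)[Si](C)(C)Cl
Why: Silyl ether formation on the hydrogen-bonded phenol marks, with a fluoride-labile group, the one ring A oxygen that will become O1.

Step 10
Reactants: 11 ring B ketone; 19 ring A aldehyde
Product: 21 aldol adduct 3-(ring A aryl)-1-(ring B aryl)-3-hydroxy-2-(methoxymethoxy)propan-1-one (racemic diastereomer mixture), via lithium enolate 20 (not isolated)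
Conditions: LiN(i-Pr)2, THF, −78 °C; then 19, −78 °C; AcOH, −78 °C
Reagents that add atoms: none
Why: Aldol addition of the chelated lithium Z-enolate of the α-alkoxy ketone to the aldehyde forms the C3–C4 bond, the cold acidic quench forestalls retro-aldol cleavage and silyl transfer from the aryl oxygen to the alkoxide, and the two new stereocentres need no control because the next step erases one and makes the other labile.

Step 11
Reactants: 21 aldol adduct
Product: 22 2-(methoxymethoxy)-1-(ring A aryl)-3-(ring B aryl)propane-1,3-dione (C3 configurationally labile)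
Conditions: Dess–Martin periodinane, CH2Cl2, 0 °C → rt
Reagents that add atoms: none
Why: Dess–Martin oxidation of the benzylic secondary alcohol to the C4 ketone under near-neutral conditions should spare the MOM and silyl ethers and the alkenes.

Step 12
Reactants: 22 1,3-diketone
Product: 23 (2S,3R)-syn hydroxy ketone (flavanonol numbering; C2–OH free; C3–OMOM; ring A OTBS)
Conditions: RuCl(p-cymene)[(R,R)-TsDPEN] (5 mol %), HCO2H/Et3N (5:2), CH2Cl2, 30 °C
Reagents that add atoms: none
Why: The hydride of the divalent ruthenium complex, formed from formate, passes to the ring B carbonyl carbon C2 while the ligand N–H proton passes to its oxygen in a concerted six-membered outer-sphere transition state, so only the C2–H and O–H bonds form (Noyori asymmetric transfer hydrogenation). The closest known reaction type is transfer hydrogenation with dynamic kinetic resolution of α-alkoxy β-keto esters and 2-substituted 1,3-diketones. No ring closes in this step. C2 is controlled by the hand of the ligand: with (R,R)-TsDPEN the ring B aryl group should lie against the p-cymene ligand (CH/π contact) and hydride should add to the face that gives 2S (the spatial sense of (R)-1-phenylethanol; the descriptor is S because the C3 branch outranks the aryl group). C3 is controlled by dynamic kinetic resolution: in the triethylamine–formic acid medium the doubly activated C3–H epimerises through the enol faster than hydride is transferred, and the catalyst consumes the C3 epimer whose OMOM group fits the transition state, which should give the syn (2S,3R) product. The step needs chemoselectivity for the ring B ketone over the ring A ketone and the four alkenes; the ring A carbonyl is flanked by OTBS and OMOM and twisted out of conjugation, and the outer-sphere hydride does not touch isolated C=C bonds.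

Step 13
Reactants: 23 (2S,3R)-syn hydroxy ketone
Product: 24 (2S,3R)-syn hydroxy ketone with free ring A phenol
Conditions: TBAF, AcOH, THF, 0 °C
Reagents that add atoms: none
Why: Fluoride-mediated desilylation of the aryl silyl ether, buffered with acetic acid so that the phenoxide is protonated at once and neither retro-aldol cleavage nor C3 epimerisation should set in, while MOM ethers are inert to fluoride.

Step 14
Reactants: 24 phenol
Product: 26 (2R,3R)-trans penta-MOM flavanonol, via oxyphosphonium phenoxide 25 (not isolated)
Conditions: PPh3, DIAD, THF, 0 °C → rt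
Reagents that add atoms: none
Why: Intramolecular Mitsunobu etherification in which the acidic ortho-acyl phenol displaces the oxyphosphonium group at C2 in a 6-exo-tet SN2 closure with inversion, turning 2S into 2R and giving the 2,3-trans ring C while C3 is untouched.

Step 15
Reactants: 26 (2R,3R)-trans penta-MOM flavanonol
Product: 27 target, (2R,3R)-2-(3-geranyl-2,4-dihydroxyphenyl)-3,5,7-trihydroxy-6-prenyl-2,3-dihydro-4H-chromen-4-one
Conditions: HCl (3 M aq), MeOH, 40 °C
Reagents that add atoms: none
Why: Acid-catalysed acetal exchange with methanol (MOM cleavage) should free the four phenols and the C3 hydroxyl, the dilute acid and mild temperature being chosen so that the ortho-prenyl and ortho-geranyl phenols do not cyclise to chromans and any reversible opening at C2 returns the favoured trans isomer.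

**Compound list**

1 | methyl glycolate (methyl 2-hydroxyacetate) | COC(=O)CO | starting material
2 | methyl 2-(methoxymethoxy)acetate | COCOCC(=O)OC | intermediate
3 | N-methoxy-N-methyl-2-(methoxymethoxy)acetamide | COCOCC(=O)N(C)OC | intermediate
4 | resorcinol | Oc1cccc(O)c1 | starting material
5 | 1,3-bis(methoxymethoxy)benzene | COCOc1cccc(OCOC)c1 | intermediate
6 | geranyl bromide, (2E)-1-bromo-3,7-dimethylocta-2,6-diene | CC(C)=CCC/C(C)=C/CBr | starting material
7 | [2,6-bis(methoxymethoxy)phenyl]lithium (not isolated) | [Li]c1c(OCOC)cccc1OCOC | intermediate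
8 | 2-[(2E)-3,7-dimethylocta-2,6-dien-1-yl]-1,3-bis(methoxymethoxy)benzene | CC(C)=CCC/C(C)=C/Cc1c(OCOC)cccc1OCOC | intermediate
9 | {3-[(2E)-3,7-dimethylocta-2,6-dien-1-yl]-2,4-bis(methoxymethoxy)phenyl}lithium (not isolated) | CC(C)=CCC/C(C)=C/Cc1c(OCOC)ccc([Li])c1OCOC | intermediate
10 | lithium 1-{3-[(2E)-3,7-dimethylocta-2,6-dien-1-yl]-2,4-bis(methoxymethoxy)phenyl}-1-[methoxy(methyl)amino]-2-(methoxymethoxy)ethan-1-olate, racemic (not isolated) | CC(C)=CCC/C(C)=C/Cc1c(OCOC)ccc(C(O[Li])(COCOC)N(C)OC)c1OCOC | intermediate
11 | 1-{3-[(2E)-3,7-dimethylocta-2,6-dien-1-yl]-2,4-bis(methoxymethoxy)phenyl}-2-(methoxymethoxy)ethan-1-one | CC(C)=CCC/C(C)=C/Cc1c(OCOC)ccc(C(=O)COCOC)c1OCOC | intermediate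
12 | 2,4,6-trihydroxybenzaldehyde | O=Cc1c(O)cc(O)cc1O | starting material
13 | 2-hydroxy-4,6-bis(methoxymethoxy)benzaldehyde | O=Cc1c(O)cc(OCOC)cc1OCOC | intermediate
14 | prenyl bromide (1-bromo-3-methylbut-2-ene) | CC(C)=CCBr | starting material
15 | 2,4-bis(methoxymethoxy)-6-[(3-methylbut-2-en-1-yl)oxy]benzaldehyde | O=Cc1c(OCC=C(C)C)cc(OCOC)cc1OCOC | intermediate
16 | 2,4-bis(methoxymethoxy)-5-(2-methylbut-3-en-2-yl)-6-oxocyclohexa-1,3-diene-1-carbaldehyde, racemic (not isolated) | O=CC1=C(OCOC)C=C(OCOC)C(C(C)(C)C=C)C1=O | intermediate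
17 | 2,4-bis(methoxymethoxy)-3-(3-methylbut-2-en-1-yl)-6-oxocyclohexa-1,4-diene-1-carbaldehyde, racemic (not isolated) | O=CC1=C(OCOC)C(CC=C(C)C)C(OCOC)=CC1=O | intermediate
18 | 6-hydroxy-2,4-bis(methoxymethoxy)-3-(3-methylbut-2-en-1-yl)benzaldehyde | O=Cc1c(O)cc(OCOC)c(CC=C(C)C)c1OCOC | intermediate
19 | 6-[(tert-butyldimethylsilyl)oxy]-2,4-bis(methoxymethoxy)-3-(3-methylbut-2-en-1-yl)benzaldehyde | O=Cc1c(O[Si](C)(C)C(C)(C)C)cc(OCOC)c(CC=C(C)C)c1OCOC | intermediate
20 | lithium (Z)-enolate of 11, lithium (Z)-1-{3-geranyl-2,4-bis(methoxymethoxy)phenyl}-2-(methoxymethoxy)ethen-1-olate (not isolated) | CC(C)=CCC/C(C)=C/Cc1c(OCOC)ccc(/C(O[Li])=C/OCOC)c1OCOC | intermediate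
21 | 3-{6-[(tert-butyldimethylsilyl)oxy]-2,4-bis(methoxymethoxy)-3-(3-methylbut-2-en-1-yl)phenyl}-1-{3-[(2E)-3,7-dimethylocta-2,6-dien-1-yl]-2,4-bis(methoxymethoxy)phenyl}-3-hydroxy-2-(methoxymethoxy)propan-1-one, racemic mixture of diastereomers | CC(C)=CCC/C(C)=C/Cc1c(OCOC)ccc(C(=O)C(OCOC)C(O)c2c(O[Si](C)(C)C(C)(C)C)cc(OCOC)c(CC=C(C)C)c2OCOC)c1OCOC | intermediate
22 | 1-{6-[(tert-butyldimethylsilyl)oxy]-2,4-bis(methoxymethoxy)-3-(3-methylbut-2-en-1-yl)phenyl}-3-{3-[(2E)-3,7-dimethylocta-2,6-dien-1-yl]-2,4-bis(methoxymethoxy)phenyl}-2-(methoxymethoxy)propane-1,3-dione, C3 configurationally labile | CC(C)=CCC/C(C)=C/Cc1c(OCOC)ccc(C(=O)C(OCOC)C(=O)c2c(O[Si](C)(C)C(C)(C)C)cc(OCOC)c(CC=C(C)C)c2OCOC)c1OCOC | intermediate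
23 | (2R,3S)-1-{6-[(tert-butyldimethylsilyl)oxy]-2,4-bis(methoxymethoxy)-3-(3-methylbut-2-en-1-yl)phenyl}-3-{3-[(2E)-3,7-dimethylocta-2,6-dien-1-yl]-2,4-bis(methoxymethoxy)phenyl}-3-hydroxy-2-(methoxymethoxy)propan-1-one; in flavanonol numbering C2 S, C3 R, syn | CC(C)=CCC/C(C)=C/Cc1c(OCOC)ccc([C@H](O)[C@@H](OCOC)C(=O)c2c(O[Si](C)(C)C(C)(C)C)cc(OCOC)c(CC=C(C)C)c2OCOC)c1OCOC | intermediate
24 | (2R,3S)-3-{3-[(2E)-3,7-dimethylocta-2,6-dien-1-yl]-2,4-bis(methoxymethoxy)phenyl}-3-hydroxy-1-[6-hydroxy-2,4-bis(methoxymethoxy)-3-(3-methylbut-2-en-1-yl)phenyl]-2-(methoxymethoxy)propan-1-one; in flavanonol numbering C2 S, C3 R | CC(C)=CCC/C(C)=C/Cc1c(OCOC)ccc([C@H](O)[C@@H](OCOC)C(=O)c2c(O)cc(OCOC)c(CC=C(C)C)c2OCOC)c1OCOC | intermediate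
25 | C2-O-triphenylphosphonium derivative of 24 with ring A phenoxide (zwitterion, not isolated) | CC(C)=CCC/C(C)=C/Cc1c(OCOC)ccc([C@H](O[P+](c2ccccc2)(c2ccccc2)c2ccccc2)[C@@H](OCOC)C(=O)c2c([O-])cc(OCOC)c(CC=C(C)C)c2OCOC)c1OCOC | intermediate
26 | (2R,3R)-2-{3-[(2E)-3,7-dimethylocta-2,6-dien-1-yl]-2,4-bis(methoxymethoxy)phenyl}-3,5,7-tris(methoxymethoxy)-6-(3-methylbut-2-en-1-yl)-2,3-dihydro-4H-chromen-4-one | CC(C)=CCC/C(C)=C/Cc1c(OCOC)ccc([C@H]2Oc3cc(OCOC)c(CC=C(C)C)c(OCOC)c3C(=O)[C@@H]2OCOC)c1OCOC | intermediate
27 | (2R,3R)-2-{3-[(2E)-3,7-dimethylocta-2,6-dien-1-yl]-2,4-dihydroxyphenyl}-3,5,7-trihydroxy-6-(3-methylbut-2-en-1-yl)-2,3-dihydro-4H-chromen-4-one | CC(C)=CCC/C(C)=C/Cc1c(O)ccc([C@H]2Oc3cc(O)c(CC=C(C)C)c(O)c3C(=O)[C@@H]2O)c1O | target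

**Step count and risks**

Total steps: 15. Longest linear sequence: 10 steps (from 12 through steps 6–9 and 10–15 to 27).

Steps most likely to fail:

1. Step 12 (transfer hydrogenation with dynamic resolution). What may go wrong: hydride transfer to the crowded ortho-alkoxy aryl ketone may be slow; facial selection at C2 or the syn/anti partition may be poor; the aryl silyl ether may be shed in the formic acid medium, after which the free phenol would add to the C2 ketone. Should the sense at C2 be opposite to the model, the enantiomeric ligand is used. Fallback, setting out from 22 and returning at 23 with no new compound: asymmetric hydrogenation under hydrogen pressure with a divalent ruthenium diphosphine halide catalyst, RuBr2[(R)-BINAP] or its enantiomer, whichever hand gives 2S (H2 50 bar, CH2Cl2/EtOH, 50 °C). This abandons outer-sphere transfer from formate for inner-sphere reduction of a substrate–metal chelate through the C2 carbonyl and the neighbouring oxygen, the classical hydrogenation with dynamic kinetic resolution of α-substituted β-keto carbonyl compounds. No formic acid is present, and isolated trisubstituted alkenes are not reduced by this catalyst class.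

2. Step 14 (Mitsunobu closure of ring C). What may go wrong: loss of the C3 proton from the activated alcohol (elimination across C2–C3, C3–H being α to the C4 ketone), or ionisation of the electron-rich benzylic oxyphosphonium ion with loss of stereospecificity. Fallback, setting out from 24 and returning at 26 with no new compound: acid-catalysed dehydrative ring closure through the C2 benzylic cation (camphorsulfonic acid, catalytic, in hexafluoropropan-2-ol/CH2Cl2, 0 °C), the way electron-rich 1,3-diarylpropanols are closed to flavans. The 2',4'-dioxygenated ring B stabilises the cation, the only free phenol captures it in a six-membered closure, and reversible opening and closing should funnel the material to the 2,3-trans isomer, so this route does not depend on the configuration at C2.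

3. Step 8 (para-Claisen–Cope rearrangement). What may go wrong: the ortho dienone may enolise before the Cope shift, leaving a reversed 1,1-dimethylallyl group next to the free hydroxyl, and the aldehyde may degrade at 200 °C. Fallback, setting out from 13 and returning at 19: silylation of 13 (TBSCl, imidazole, DMF) to 2-[(tert-butyldimethylsilyl)oxy]-4,6-bis(methoxymethoxy)benzaldehyde F1. Condensation with N,N'-dimethylethane-1,2-diamine (MgSO4, CH2Cl2, rt) masks the aldehyde as the cyclic aminal 2-{2-[(tert-butyldimethylsilyl)oxy]-4,6-bis(methoxymethoxy)phenyl}-1,3-dimethylimidazolidine F2. Directed ortho-metalation with s-BuLi/TMEDA (THF, −78 °C) at the one ring carbon flanked by both OMOM groups, then CuI-catalysed allylation with prenyl bromide 14, gives 2-{6-[(tert-butyldimethylsilyl)oxy]-2,4-bis(methoxymethoxy)-3-(3-methylbut-2-en-1-yl)phenyl}-1,3-dimethylimidazolidine F3. Mild hydrolysis of the aminal (aqueous citric acid, THF, rt) then gives 19. Regiochemistry here rests on lithiation between two OMOM groups instead of on a pericyclic relay.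

Further compounds
F0 | step 12 | none | none
F0 | step 14 | none | none
F1 | step 8 | 2-[(tert-butyldimethylsilyl)oxy]-4,6-bis(methoxymethoxy)benzaldehyde | O=Cc1c(O[Si](C)(C)C(C)(C)C)cc(OCOC)cc1OCOC
F2 | step 8 | 2-{2-[(tert-butyldimethylsilyl)oxy]-4,6-bis(methoxymethoxy)phenyl}-1,3-dimethylimidazolidine | CN1CCN(C)C1c1c(O[Si](C)(C)C(C)(C)C)cc(OCOC)cc1OCOC
F3 | step 8 | 2-{6-[(tert-butyldimethylsilyl)oxy]-2,4-bis(methoxymethoxy)-3-(3-methylbut-2-en-1-yl)phenyl}-1,3-dimethylimidazolidine | CN1CCN(C)C1c1c(O[Si](C)(C)C(C)(C)C)cc(OCOC)c(CC=C(C)C)c1OCOC
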